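Retrosynthesis: the benzyl-masked 3'-O–H bond and the O5–CH3 and O8–CH3 bonds are cut first, aromatic ring A is then read as the tautomer of a dihydropyranone-fused para-quinone, and the pyranone is cut at C4–C4a and O1–C2.
Enabling feature: in ring A the C5 and C8 oxygens are para, O1 (on C8a) and the C7 methoxy group flank C8, and C4a sits between C8a and C5. This is the pattern of 2-hydroxy-6-methoxy-1,4-benzoquinone, whose enolic C3 and hydroxyl O2 become C4a and O1.
Forward order: ring A (as the quinone) and ring B (isovanillin) are bought. The pyranone ring is closed between them by a domino Michael addition–lactonization on an arylidene Meldrum's acid (step 4). Ring A is then aromatized by base-mediated tautomerization, which also creates C3=C4 (step 5), and O-methylation and debenzylation finish the route.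
Stereochemistry: the target is achiral. The only stereocenter of the route (C4 of the annulation product) is formed racemic and is erased in the aromatization.

Key step: step 4

Remark: bicyclic compounds carry coumarin numbering (O1, C2 to C8a). Quinone 2 is numbered with C1=O between the hydroxyl-bearing C2 and the methoxy-bearing C6 and is assumed to react as this 2-hydroxy-1,4-quinone tautomer. Compounds 1, 3 and 5 are taken as commercial.

Step 1
Reactants: 1 2,6-dimethoxy-1,4-benzoquinone
Product: 2 2-hydroxy-6-methoxy-1,4-benzoquinone
Conditions: NaOH (1.1 equiv), H2O–THF, 0 °C to rt, N2; then 1 M HCl to pH 2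
Reagents that add atoms: sodium hydroxide, [Na+].[OH-]
Why: Hydroxide adds to the methoxy-bearing β-carbon of the vinylogous methyl ester and expels methoxide (addition–elimination, vinylogous saponification); the vinylogous carboxylate formed is no longer electrophilic, so the second, equivalent methoxy group should stay.

Step 2
Reactants: 3 isovanillin (3-hydroxy-4-methoxybenzaldehyde)
Product: 4 3-benzyloxy-4-methoxybenzaldehyde
Conditions: BnBr, K2CO3, DMF, rt
Reagents that add atoms: benzyl bromide, BrCc1ccccc1
Why: Williamson ether synthesis on the phenoxide; the benzyl ether should withstand the amine bases and the carbonate/iodomethane of the later steps and can be removed at the end without touching the methyl ethers.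

Step 3
Reactants: 4 3-benzyloxy-4-methoxybenzaldehyde; 5 Meldrum's acid (2,2-dimethyl-1,3-dioxane-4,6-dione)
Product: 6 5-(3-benzyloxy-4-methoxybenzylidene)-2,2-dimethyl-1,3-dioxane-4,6-dione
Conditions: piperidinium acetate (10 mol %), EtOH, rt
Reagents that add atoms: none
Why: Knoevenagel condensation of a non-enolizable aryl aldehyde with the highly acidic methylene of 5; the arylidene product should crystallize from the medium.

Step 4
Reactants: 2 2-hydroxy-6-methoxy-1,4-benzoquinone; 6 5-(3-benzyloxy-4-methoxybenzylidene)-2,2-dimethyl-1,3-dioxane-4,6-dione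
Product: 9 4-(3-benzyloxy-4-methoxyphenyl)-7-methoxy-3,4-dihydro-2H-chromene-2,5,8-trione (racemic), via Michael adduct 7 (not isolated), via lactone acid 8 (not isolated)
Conditions: Et3N (20 mol %), MeCN, 80 °C, N2
Reagents that add atoms: none
Why: Et3N converts the vinylogous acid 2 into its ambident anion, which adds through C3, its only enolic carbon, to the benzylidene carbon of the doubly activated alkene 6 (Michael addition, C4–C4a bond) to give 7. The adjacent enol oxygen O2 then attacks one carbonyl group of the dioxanedione, which opens with loss of acetone to the malonic half-acid lactone 8 (O1–C2 bond), and decarboxylation at 80 °C leaves the C3 methylene of 9. The closest known reaction type is the domino Michael addition–lactonization of 2-hydroxy-1,4-naphthoquinone with arylidene Meldrum's acids, which gives 4-aryl-3,4-dihydropyranone-fused para-quinones. The one ring closed, the six-membered lactone, forms by 6-exo-trig attack of oxygen on the acyl carbon (addition–elimination). The new stereocenter C4 is created from achiral partners under an achiral catalyst, so 9 is racemic, which is harmless because C4 becomes sp2 in step 5. The step needs C–C bond formation at C3 and acylation at O2 instead of the tautomeric O4 (which would give the ortho-quinone lactone and, later, the 5,6,7-oxygenation pattern): C3 is the only nucleophilic carbon, and the hydroxyl of the adduct sits on O2 in the favoured para-quinone tautomer, in which the C6 methoxy group stays conjugated to C4=O as a vinylogous ester, so the para-quinone lactone should be the product, as it is in the naphthoquinone series.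

Step 5
Reactants: 9 4-(3-benzyloxy-4-methoxyphenyl)-7-methoxy-3,4-dihydro-2H-chromene-2,5,8-trione
Product: 11 4-(3-benzyloxy-4-methoxyphenyl)-5,8-dihydroxy-7-methoxy-2H-chromen-2-one, via ortho-quinone methide 10 (not isolated)
Conditions: DBU (0.3 equiv), degassed MeCN, 50 °C, Ar; then AcOH
Reagents that add atoms: none
Why: Proposed new method: 9 and 11 are isomers, so neither oxidant nor reductant is needed; DBU should remove the C4–H (benzylic to ring B and vinylogously α to the C8 carbonyl through C4a=C8a), protonation of the dienolate on O8 gives the ortho-quinone methide 10 (C4=C4a–C5=O), and a second vinylogous proton shift from C3 (α to the lactone carbonyl) to O5 aromatizes ring A and creates C3=C4, driven by the gain of a benzene ring and a conjugated coumarin and erasing the C4 stereocenter; the closest known reaction types are the amine-mediated tautomerization of alkyl-1,4-benzoquinones to ortho-quinone methides (prenylquinone to chromenol) and the proton shift of ortho-quinone methides to 2-alkenylphenols.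

Step 6
Reactants: 11 4-(3-benzyloxy-4-methoxyphenyl)-5,8-dihydroxy-7-methoxy-2H-chromen-2-one
Product: 12 4-(3-benzyloxy-4-methoxyphenyl)-5,7,8-trimethoxy-2H-chromen-2-one
Conditions: MeI (excess), K2CO3, degassed acetone, reflux, Ar
Reagents that add atoms: iodomethane, CI
Why: Double Williamson O-methylation of the two phenols; the coumarin lactone is stable to anhydrous carbonate, and exclusion of oxygen keeps the hydroquinone dianion from being oxidized to the coumarin-5,8-quinone.

Step 7
Reactants: 12 4-(3-benzyloxy-4-methoxyphenyl)-5,7,8-trimethoxy-2H-chromen-2-one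
Product: 13 3'-hydroxy-5,7,8,4'-tetramethoxy-4-phenylcoumarin, i.e. 4-(3-hydroxy-4-methoxyphenyl)-5,7,8-trimethoxy-2H-chromen-2-one
Conditions: H2 (1 atm), 10% Pd/C, EtOAc–MeOH, rt, stopped after uptake of 1 equiv
Reagents that add atoms: none
Why: Catalytic hydrogenolysis of the benzyl aryl ether leaves the methyl ethers and the lactone untouched, and the trisubstituted, aryl-conjugated C3=C4 bond, shielded by the 5-methoxy group, should be reduced far more slowly than the O–benzyl bond is cleaved.

Compound list
1 | 2,6-dimethoxy-1,4-benzoquinone | COC1=CC(=O)C=C(OC)C1=O | starting material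
2 | 2-hydroxy-6-methoxy-1,4-benzoquinone | COC1=CC(=O)C=C(O)C1=O | intermediate
3 | isovanillin (3-hydroxy-4-methoxybenzaldehyde) | COc1ccc(C=O)cc1O | starting material
4 | 3-benzyloxy-4-methoxybenzaldehyde | COc1ccc(C=O)cc1OCc1ccccc1 | intermediate
5 | Meldrum's acid (2,2-dimethyl-1,3-dioxane-4,6-dione) | CC1(C)OC(=O)CC(=O)O1 | starting material
6 | 5-(3-benzyloxy-4-methoxybenzylidene)-2,2-dimethyl-1,3-dioxane-4,6-dione | CC1(C)OC(=O)C(=Cc2ccc(OC)c(OCc3ccccc3)c2)C(=O)O1 | intermediate
7 | 5-[(3-benzyloxy-4-methoxyphenyl)(2-hydroxy-4-methoxy-3,6-dioxocyclohexa-1,4-dien-1-yl)methyl]-2,2-dimethyl-1,3-dioxane-4,6-dione (racemic Michael adduct) | CC1(C)OC(=O)C(C(c2ccc(OC)c(OCc3ccccc3)c2)C2=C(O)C(=O)C(OC)=CC2=O)C(=O)O1 | intermediate (not isolated)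
8 | 4-(3-benzyloxy-4-methoxyphenyl)-7-methoxy-2,5,8-trioxo-3,4,5,8-tetrahydro-2H-chromene-3-carboxylic acid (racemic, diastereomer mixture) | O=C1OC2=C(C(=O)C=C(OC)C2=O)C(c2ccc(OC)c(OCc3ccccc3)c2)C1C(=O)O | intermediate (not isolated)
9 | 4-(3-benzyloxy-4-methoxyphenyl)-7-methoxy-3,4-dihydro-2H-chromene-2,5,8-trione (racemic at C4) | O=C1CC(c2ccc(OC)c(OCc3ccccc3)c2)C2=C(O1)C(=O)C(OC)=CC2=O | intermediate
10 | 4-(3-benzyloxy-4-methoxyphenyl)-8-hydroxy-7-methoxy-3H-chromene-2,5-dione (ortho-quinone methide tautomer of 9) | O=C1CC(c2ccc(OC)c(OCc3ccccc3)c2)=C2C(=O)C=C(OC)C(O)=C2O1 | intermediate (not isolated)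
11 | 4-(3-benzyloxy-4-methoxyphenyl)-5,8-dihydroxy-7-methoxy-2H-chromen-2-one | O=c1cc(-c2ccc(OC)c(OCc3ccccc3)c2)c2c(O)cc(OC)c(O)c2o1 | intermediate
12 | 4-(3-benzyloxy-4-methoxyphenyl)-5,7,8-trimethoxy-2H-chromen-2-one | COc1ccc(-c2cc(=O)oc3c(OC)c(OC)cc(OC)c23)cc1OCc1ccccc1 | intermediate
13 | 3'-hydroxy-5,7,8,4'-tetramethoxy-4-phenylcoumarin | COc1ccc(-c2cc(=O)oc3c(OC)c(OC)cc(OC)c23)cc1O | target

Total step count: 7. Longest linear sequence: 6 steps (3 to 13 through steps 2 to 7); the quinone branch (step 1) joins at step 4.

Steps most likely to fail

Step 5 (the proposed tautomerization). The C4 deprotonation may be too slow to compete with base-induced opening of the activated enol lactone (elimination to a ketene and re-closure on O5, or attack by adventitious nucleophiles). Electron exchange between quinone 9 and hydroquinone 11 may also divert material. The fallback uses known chemistry, sets out from 9 and returns at 12, passing 11 by. The quinone is reduced with Na2S2O4 (EtOAc–H2O, rt) to 4-(3-benzyloxy-4-methoxyphenyl)-5,8-dihydroxy-7-methoxy-3,4-dihydro-2H-chromen-2-one F1. Both phenols are methylated (MeI, K2CO3, dry acetone, Ar) to 4-(3-benzyloxy-4-methoxyphenyl)-5,7,8-trimethoxy-3,4-dihydro-2H-chromen-2-one F2. The C3–C4 bond is then dehydrogenated with DDQ in refluxing dioxane, the standard conversion of 4-aryl-3,4-dihydrocoumarins into 4-arylcoumarins, to give 12.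

Step 4 (key step). The lactone may close through the tautomeric oxygen O4 and lead into the ortho-quinone series, or the base-sensitive monocyclic hydroxyquinone may be consumed by self-condensation before the Michael addition. The fallback sets out from 6 and returns at 9. The ring oxygen is fixed first on a phenol that offers no regiochemical choice, and the quinone is made afterwards. Arylidene 6 is annulated with phloroglucinol F3 (pyridine, 90 °C; Michael addition–lactonization with loss of acetone and CO2) to 4-(3-benzyloxy-4-methoxyphenyl)-5,7-dihydroxy-3,4-dihydro-2H-chromen-2-one F4. Teuber oxidation with Fremy's salt, (KSO3)2NO, in aqueous KH2PO4–acetone at rt oxidizes para to the 5-hydroxyl (C8 is the only free para position) to 4-(3-benzyloxy-4-methoxyphenyl)-7-hydroxy-3,4-dihydro-2H-chromene-2,5,8-trione F5. Methylation of this vinylogous acid with diazomethane (Et2O, 0 °C) gives 9.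

Step 1. Hydrolysis may not stop cleanly at one methoxy group, and hydroxide may degrade the quinone (addition at the ring CH positions, oxidative oligomerization). The fallback cannot set out from a numbered compound because it replaces 1; it starts from commercial 5-methoxyresorcinol F6 and returns at 2. Teuber oxidation of F6 with (KSO3)2NO in aqueous KH2PO4 at rt should take place para to one hydroxyl (the two such positions are equivalent) and give 2 directly.

Further compounds
F1 | step 5 | 4-(3-benzyloxy-4-methoxyphenyl)-5,8-dihydroxy-7-methoxy-3,4-dihydro-2H-chromen-2-one (racemic) | O=C1CC(c2ccc(OC)c(OCc3ccccc3)c2)c2c(O)cc(OC)c(O)c2O1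
F2 | step 5 | 4-(3-benzyloxy-4-methoxyphenyl)-5,7,8-trimethoxy-3,4-dihydro-2H-chromen-2-one (racemic) | O=C1CC(c2ccc(OC)c(OCc3ccccc3)c2)c2c(OC)cc(OC)c(OC)c2O1
F3 | step 4 | phloroglucinol (benzene-1,3,5-triol, commercial) | Oc1cc(O)cc(O)c1
F4 | step 4 | 4-(3-benzyloxy-4-methoxyphenyl)-5,7-dihydroxy-3,4-dihydro-2H-chromen-2-one (racemic) | O=C1CC(c2ccc(OC)c(OCc3ccccc3)c2)c2c(O)cc(O)cc2O1
F5 | step 4 | 4-(3-benzyloxy-4-methoxyphenyl)-7-hydroxy-3,4-dihydro-2H-chromene-2,5,8-trione (racemic) | O=C1CC(c2ccc(OC)c(OCc3ccccc3)c2)C2=C(O1)C(=O)C(O)=CC2=O
F6 | step 1 | 5-methoxyresorcinol (5-methoxybenzene-1,3-diol, commercial) | COc1cc(O)cc(O)c1
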